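The trap in a recipe is to read the loading as the catalyst that works, when the listed steps let the impurity take free catalyst one for one.

| setting | birch | cedar | autumn | spring |
|---|---|---|---|---|
| starting material | 0.10 M | 0.10 M | 0.10 M | 0.10 M |
| second substrate | 1 equiv (fed, over 40 min) | 1 equiv (fed, over 40 min) | 1.00 equiv (fed, over 40 min) | 1.00 equiv (fed, over 40 min) |
| reagent | 3 equiv | 3 equiv | 3.00 equiv | 3.00 equiv |
| free catalyst | 1.1 mol% | 1.7 mol% | 0.76 mol% | 1.5 mol% |
| impurity | 0.40 mM | 0.40 mM | 0.40 mM | 0.40 mM |
| temperature | 0 °C | 15 °C |  |  |
| remark | run made earlier; the fed solution adds 0.10 times the starting volume | run made earlier; the fed solution adds 0.10 times the starting volume | at 5 °C until 8.0 min, from then on at 25 °C; the fed solution adds 0.10 times the starting volume | at 5 °C throughout; the fed solution adds 0.10 times the starting volume |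
| time |  |  | 40 min | 40 min |

- birch (time / min: target / %, starting material / %): 3.00: 2, 97; 8.00: 10, 91; 15.0: 20, 82; 40.0: 42, 65
- cedar (time / min: target / %, starting material / %): 6.00: 19, 85; 12.0: 27, 69; 20.0: 43, 61; 25.0: 44, 49

(scatter of a reading: 2 percentage points)

1. which of the two ends with the higher amount of target, in percent of the starting material charged ("neither" if they lie within 2 percentage points) (autumn / spring / neither)
2. target at the end, in percent of the starting material charged, autumn
3. target at the end, in percent of the starting material charged, spring

- amounts are per litre of the starting volume; all of the dose is in the solution fed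
- the analysis behind the earlier runs scatters by 2 percentage points, standard deviation
- steps under discussion: starting material + free catalyst <-> catalyst intermediate A; reagent + catalyst intermediate A -> free catalyst + target; second substrate + free catalyst <-> catalyst intermediate B; reagent + catalyst intermediate B -> free catalyst + second product; 2 free catalyst <-> resting dimer; free catalyst + impurity -> spent catalyst A; free catalyst -> spent catalyst B

Minutes of the meeting at the blackboard. The first speaker noted that spring carries twice the catalyst of autumn. She called that ratio the zero of the scale, since at equal shares lost, working catalyst stands in the ratio of the charges.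

The second speaker replied that the shares are not equal. Autumn sets 0.40 mM of impurity against 0.760 mM of catalyst, which gives 52.6%. He named this the titrated share: [impurity] at the start over [free catalyst] charged, counted one for one. Spring gives 26.7%, so the working catalyst left stands at 3.06 to one in favour of spring, wider than the ratio of the charges. He granted that this is an assumption, as neither earlier run reads a spent catalyst.

The first speaker objected that autumn goes to 25 °C at 8.0 min and might win back the gap. The second speaker answered that the earlier runs cannot size such a gain: cedar stayed at 15 °C throughout, and its target readings of 43% at 20.0 min and 44% at 25.0 min are a step of 1 percentage point against a scatter of 2 points, while its starting material read 61% and 49% at those times, so that reaction went on. The meeting left the gain from warmth open and, on the ratio of working catalyst, committed to spring ending higher.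

The forecast gives 25% for autumn and 55% for spring, so spring, noting of autumn that “the impurity takes roughly half its catalyst”.

The flasks give 29.2% for autumn and 53.5% for spring, so spring ends higher.

    starting material + free catalyst ⇌ catalyst intermediate A (K = 17.0 /M, k = 4800 /M/min, Ea = 39.0 kJ/mol, ΔH = −59.0 kJ/mol)
    reagent + catalyst intermediate A → free catalyst + target (k = 18.0 /M/min, Ea = 55.0 kJ/mol)
    second substrate + free catalyst ⇌ catalyst intermediate B (K = 8.10 /M, k = 160 /M/min, Ea = 42.0 kJ/mol, ΔH = −3.00 kJ/mol)
    reagent + catalyst intermediate B → free catalyst + second product (k = 26.0 /M/min, Ea = 54.0 kJ/mol)
    2 free catalyst ⇌ resting dimer, settled at all times (K = 3300 /M, ΔH = −15.0 kJ/mol)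
    free catalyst + impurity → spent catalyst A (k = 1.20 × 10⁵ /M/min, Ea = 41.0 kJ/mol)
    free catalyst → spent catalyst B (k = 0.00420 /min, Ea = 81.0 kJ/mol)
    (constants at 5 °C)

In autumn the impurity stood at 0% by 8.00 min, with spent catalyst A at 52.6% against the titrated share of 52.6%, and after the warming spent catalyst B climbed to 24.4% at 40.0 min while target reached 29.2%. In spring the impurity was likewise at 0% at 40.0 min, with spent catalyst A at 26.7% against 26.7%, spent catalyst B at 3.00% and resting dimer at 30.3%. The spring recipe at 0.040 M of starting material has a titrated share of 66.7%; that flask holds spent catalyst A at 66.7% and ends with target at 10.5%.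

The data were generated by integration from invented constants; scatter was added.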